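## Retrosynthetic overview

1. 21 ⇐ 19: the ten-membered carbocycle and the trans-fused α-methylene lactone are made last, in one flask (C6–C7 bond by intramolecular allylation of the C6 enal, then lactonisation).
2. 19 ⇐ 18 ⇐ 13: the epoxide (first ring) comes from Shi epoxidation of the only electron-rich olefin; the bromomethyl acrylate comes from Morita–Baylis–Hillman-type homologation and SN2′ bromination of the C7 aldehyde.
3. 13 ⇐ 10: the C8–O bond and first stereocentre come from an amine-catalysed α-acyloxylation that transfers the methacrylate itself.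
4. 10 ⇐ 3 + 4 + 8: Claisen rearrangement builds C8–C9 and the C1=C10 olefin; 3 ⇐ geraniol (C1–C6, C15).
5. Ring order: epoxide, then carbocycle, then lactone.

Assumption: atoms carry germacrane numbers (lactone C6–O–C12, C13 exo-methylene, C14 acetoxymethyl, C15 methyl); the target is read from the SMILES as (1R,6R,7R,8R,10S), 4E, i.e. 1β,10α-epoxide, 8β-ester, trans-fused 12,6-lactone.

Compounds 6, 7 and 9 carry one transient carbinol centre and are used as racemates. That centre is erased in step 5, so 10 is achiral and every stereocentre of the target descends from the catalytic step 7.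

## Route

Step 1
Reactants: 1 geraniol
Product: 2 geranyl tert-butyldimethylsilyl ether
Conditions: TBSCl, imidazole, CH2Cl2, 0 °C to rt
Reagents that add atoms: tert-butyldimethylsilyl chloride, CC(C)(C)[Si](C)(C)Cl
Why: Standard imidazole-mediated silylation of the primary allylic alcohol; no stereocentre is made and the E olefin (later C4=C5) is untouched.

Step 2
Reactants: 2 geranyl tert-butyldimethylsilyl ether
Product: 3 (4E)-6-[(tert-butyldimethylsilyl)oxy]-4-methylhex-4-enal
Conditions: O3 (1.0 equiv, Sudan Red 7B end point), CH2Cl2, −78 °C; then Me2S, −78 °C to rt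
Reagents that add atoms: ozone, [O-][O+]=O
Why: Chemoselective ozonolysis: the distal isopropylidene olefin is more electron-rich than the one deactivated by the allylic silyloxy group, so one equivalent of ozone cleaves only it and Me2S reduces the ozonide to the C1 aldehyde.

Step 3
Reactants: 3 (4E)-6-[(tert-butyldimethylsilyl)oxy]-4-methylhex-4-enal; 4 2-bromoprop-2-en-1-ol
Product: 6 rac-(6E)-8-[(tert-butyldimethylsilyl)oxy]-6-methyl-2-methylideneoct-6-ene-1,3-diol, via dilithio reagent 5 (not isolated)
Conditions: 4 (1.5 equiv), t-BuLi (4.5 equiv), Et2O, −78 to 0 °C; then 3, −78 °C; aq. NH4Cl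
Reagents that add atoms: tert-butyllithium, [Li]C(C)(C)C (its lithium is carried only by intermediate 5)
Why: Bromine–lithium exchange gives the known O,2-dilithio derivative of allyl alcohol, whose vinyllithium adds 1,2 to the aldehyde (organolithium carbonyl addition); the new carbinol centre is racemic and is erased in step 5.

Step 4
Reactants: 6 rac-(6E)-8-[(tert-butyldimethylsilyl)oxy]-6-methyl-2-methylideneoct-6-ene-1,3-diol
Product: 7 rac-(6E)-8-[(tert-butyldimethylsilyl)oxy]-3-hydroxy-6-methyl-2-methylideneoct-6-en-1-yl acetate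
Conditions: AcCl (1.05 equiv), 2,4,6-collidine, CH2Cl2, −78 °C
Reagents that add atoms: acetyl chloride, CC(=O)Cl
Why: Sterically controlled acylation: at −78 °C the unhindered primary allylic hydroxyl is acetylated far faster than the secondary one, and this acetate is the C14 acetate of the target.

Step 5
Reactants: 7 rac-(6E)-8-[(tert-butyldimethylsilyl)oxy]-3-hydroxy-6-methyl-2-methylideneoct-6-en-1-yl acetate; 8 ethyl vinyl ether
Product: 10 (2Z,6E)-8-[(tert-butyldimethylsilyl)oxy]-6-methyl-2-(3-oxopropyl)octa-2,6-dien-1-yl acetate, via allyl vinyl ether 9 (not isolated)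
Conditions: 8 (solvent), Hg(OAc)2 (0.2 equiv), reflux, 18 h; K2CO3, concentrate; toluene, 110 °C, sealed tube
Reagents that add atoms: none
Why: Hg(OAc)2-catalysed transvinylation followed by thermal Claisen rearrangement through a chair transition state with the C2 chain equatorial forms the C8–C9 bond, the C7 aldehyde and the trisubstituted C1=C10 olefin with C2 trans to C9 (about 9:1, minor isomer removed by chromatography), and it destroys the racemic centre so that 10 is achiral.

Step 6
Reactants: 11 methacryloyl chloride (2 equiv; the second equivalent is entered under the reagents below)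
Product: 12 bis(2-methylprop-2-enoyl) peroxide (dimethacryloyl peroxide)
Conditions: 30% aq. H2O2 (0.5 equiv), NaOH (1.0 equiv), BHT (trace), Et2O/H2O, −5 to 0 °C; dried, titrated solution kept at −20 °C and never concentrated
Reagents that add atoms: methacryloyl chloride (second equivalent), C=C(C)C(=O)Cl; hydrogen peroxide, OO
Why: Schotten–Baumann acylation of hydrogen peroxide, in which two molecules of the acid chloride acylate the two oxygens of one H2O2 (2 RCOCl + H2O2 + 2 NaOH → (RCO2)2 + 2 NaCl + 2 H2O), is the standard way to symmetrical diacyl peroxides; the inhibitor and cold dilute handling guard against polymerisation and decomposition.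

Step 7
Reactants: 10 (2Z,6E)-8-[(tert-butyldimethylsilyl)oxy]-6-methyl-2-(3-oxopropyl)octa-2,6-dien-1-yl acetate; 12 bis(2-methylprop-2-enoyl) peroxide
Product: 13 (2R,4Z,8E)-4-(acetoxymethyl)-10-[(tert-butyldimethylsilyl)oxy]-8-methyl-1-oxodeca-4,8-dien-2-yl 2-methylprop-2-enoate (C8 = R)
Conditions: 12 (1.2 equiv), (R)-2-(triphenylmethyl)pyrrolidine (10 mol%), hydroquinone (10 mol%), THF, 0 °C, dark; cold NaHCO3 wash, used at once
Reagents that add atoms: none
Why: Proposed new method: enamine catalysis with a diacyl peroxide as electrophilic oxygen source is known only as the amine-catalysed α-benzoyloxylation of aldehydes with dibenzoyl peroxide, and here the trityl-shielded enamine of 10 should attack the weak O–O bond of 12 in the same SN2-at-oxygen manner, expel methacrylate and, after iminium hydrolysis, form the C8–O bond with the ester of the target already in place; the (R)-catalyst blocks one enamine face so that C8 is formed R (the S-catalyst gives S products in the benzoyl series), O–O attack should outrun conjugate addition to the α-methyl-substituted acrylate, and hydroquinone suppresses radical chains.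

Step 8
Reactants: 13 (2R,4Z,8E)-4-(acetoxymethyl)-10-[(tert-butyldimethylsilyl)oxy]-8-methyl-1-oxodeca-4,8-dien-2-yl 2-methylprop-2-enoate; 14 methyl propiolate
Product: 16 methyl (4R,6Z,10E)-6-(acetoxymethyl)-12-[(tert-butyldimethylsilyl)oxy]-3-hydroxy-10-methyl-4-[(2-methylprop-2-enoyl)oxy]-2-methylidenedodeca-6,10-dienoate (both C3 epimers, C3 = C7 of the target), via vinylalane 15 (not isolated)
Conditions: 14 (1.6 equiv), i-Bu2AlH (1.5 equiv), NMO (1.5 equiv), THF, 0 °C, 30 min; then 13, 0 °C, 2 h; pH 7 buffer/aq. KNaC4H4O6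
Reagents that add atoms: diisobutylaluminium hydride, CC(C)C[AlH]CC(C)C (the hydride ends on C13; aluminium and isobutyl groups are carried only by intermediate 15)
Why: Vinylalumination is a non-basic Morita–Baylis–Hillman equivalent: hydroalumination of methyl propiolate gives the α-metallated acrylate 15, which adds to the activated aldehyde at 0 °C so the labile C8 centre never meets an amine base; the new C7 carbinol centre is erased in step 9.

Step 9
Reactants: 16 methyl (4R,6Z,10E)-6-(acetoxymethyl)-12-[(tert-butyldimethylsilyl)oxy]-3-hydroxy-10-methyl-4-[(2-methylprop-2-enoyl)oxy]-2-methylidenedodeca-6,10-dienoate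
Product: 17 methyl (2Z,4R,6Z,10E)-6-(acetoxymethyl)-2-(bromomethyl)-12-[(tert-butyldimethylsilyl)oxy]-10-methyl-4-[(2-methylprop-2-enoyl)oxy]dodeca-2,6,10-trienoate
Conditions: NBS (1.3 equiv), Me2S (1.5 equiv), CH2Cl2, 0 °C to rt
Reagents that add atoms: N-bromosuccinimide, O=C1CCC(=O)N1Br
Why: Corey–Kim-type activation of the allylic alcohol and SN2′ attack of bromide at the terminal methylene give the rearranged primary allylic bromide with the usual Z geometry (C8 cis to CH2Br) of ester-derived Morita–Baylis–Hillman bromides; C8 is not involved.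

Step 10
Reactants: 17 methyl (2Z,4R,6Z,10E)-6-(acetoxymethyl)-2-(bromomethyl)-12-[(tert-butyldimethylsilyl)oxy]-10-methyl-4-[(2-methylprop-2-enoyl)oxy]dodeca-2,6,10-trienoate
Product: 18 methyl (2Z,4R,6Z,10E)-6-(acetoxymethyl)-2-(bromomethyl)-10-methyl-4-[(2-methylprop-2-enoyl)oxy]-12-oxododeca-2,6,10-trienoate
Conditions: DDQ (1.3 equiv), CH2Cl2/pH 7 phosphate buffer (10:1), rt
Reagents that add atoms: none
Why: Known direct oxidative cleavage of allylic silyl ethers by DDQ: hydride abstraction from the electron-rich C6 methylene gives a silyloxocarbenium ion that water desilylates to the enal, leaving the 4E geometry and the electron-poorer C1=C10, C7=C11 and methacrylate olefins alone.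

Step 11
Reactants: 18 methyl (2Z,4R,6Z,10E)-6-(acetoxymethyl)-2-(bromomethyl)-10-methyl-4-[(2-methylprop-2-enoyl)oxy]-12-oxododeca-2,6,10-trienoate
Product: 19 methyl (2Z,4R)-5-{(2S,3R)-2-(acetoxymethyl)-3-[(3E)-3-methyl-5-oxopent-3-en-1-yl]oxiran-2-yl}-2-(bromomethyl)-4-[(2-methylprop-2-enoyl)oxy]pent-2-enoate (epoxide C1 = R, C10 = S)
Conditions: D-fructose-derived Shi ketone (1,2:4,5-di-O-isopropylidene-β-D-erythro-2,3-hexodiulo-2,6-pyranose, 1.0 equiv), Oxone (2KHSO5·KHSO4·K2SO4), NaHCO3, MeCN/aq. Na2(EDTA), 0 °C, pH about 8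
Reagents that add atoms: potassium peroxymonosulfate, [K+].[O-]S(=O)(=O)OO
Why: Shi epoxidation (chiral dioxirane, spiro transition state): C1=C10 is now the only nucleophilic olefin (C4=C5 is conjugated to the aldehyde, the others are acrylates), and the D-fructose-derived ketone delivers oxygen to the face that gives the (1R,10S) trans-epoxide for this olefin class independently of C8; the near-neutral bicarbonate protocol spares the allylic bromide and the esters.

Step 12
Reactants: 19 methyl (2Z,4R)-5-{(2S,3R)-2-(acetoxymethyl)-3-[(3E)-3-methyl-5-oxopent-3-en-1-yl]oxiran-2-yl}-2-(bromomethyl)-4-[(2-methylprop-2-enoyl)oxy]pent-2-enoate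
Product: 21 target, (1R,6R,7R,8R,10S,4E)-14-acetoxy-1,10-epoxy-8-(methacryloyloxy)germacra-4,11(13)-dien-12,6-olide, via hydroxy ester 20 (not isolated)
Conditions: CrCl2 (6 equiv), THF, syringe-pump addition of 19 to 2 mM, rt; aq. NH4Cl; PPTS (cat.), CH2Cl2, rt if lactonisation is incomplete
Reagents that add atoms: none
Why: Intramolecular Nozaki–Hiyama-type (Barbier) allylation: divalent chromium turns the allylic bromide into an equilibrating allylchromium that adds through its γ-carbon (C7) to the C6 aldehyde in a chair transition state with C5 and C8 both equatorial, giving the anti adduct (trans H6/H7, as in chromium-mediated closures of other germacranolides) on the face that keeps the C8 ester outside the forming crown-shaped ring, and the C6 alkoxide then closes the trans-fused α-methylene lactone with loss of methanol.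

## Compound list

1 | geraniol | CC(C)=CCC/C(C)=C/CO | starting material
2 | geranyl tert-butyldimethylsilyl ether | CC(C)=CCC/C(C)=C/CO[Si](C)(C)C(C)(C)C | intermediate
3 | (4E)-6-[(tert-butyldimethylsilyl)oxy]-4-methylhex-4-enal | O=CCC/C(C)=C/CO[Si](C)(C)C(C)(C)C | intermediate
4 | 2-bromoprop-2-en-1-ol | C=C(Br)CO | starting material
5 | lithium 2-lithioprop-2-en-1-olate (O,2-dilithio derivative of allyl alcohol) | C=C([Li])CO[Li] | intermediate (not isolated)
6 | rac-(6E)-8-[(tert-butyldimethylsilyl)oxy]-6-methyl-2-methylideneoct-6-ene-1,3-diol | C=C(CO)C(O)CC/C(C)=C/CO[Si](C)(C)C(C)(C)C | intermediate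
7 | rac-(6E)-8-[(tert-butyldimethylsilyl)oxy]-3-hydroxy-6-methyl-2-methylideneoct-6-en-1-yl acetate | C=C(COC(C)=O)C(O)CC/C(C)=C/CO[Si](C)(C)C(C)(C)C | intermediate
8 | ethyl vinyl ether | C=COCC | starting material
9 | rac-(6E)-8-[(tert-butyldimethylsilyl)oxy]-3-(ethenyloxy)-6-methyl-2-methylideneoct-6-en-1-yl acetate | C=C(COC(C)=O)C(OC=C)CC/C(C)=C/CO[Si](C)(C)C(C)(C)C | intermediate (not isolated)
10 | (2Z,6E)-8-[(tert-butyldimethylsilyl)oxy]-6-methyl-2-(3-oxopropyl)octa-2,6-dien-1-yl acetate | O=CCC/C(COC(C)=O)=C/CC/C(C)=C/CO[Si](C)(C)C(C)(C)C | intermediate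
11 | methacryloyl chloride | C=C(C)C(=O)Cl | starting material
12 | bis(2-methylprop-2-enoyl) peroxide | C=C(C)C(=O)OOC(=O)C(C)=C | intermediate
13 | (2R,4Z,8E)-4-(acetoxymethyl)-10-[(tert-butyldimethylsilyl)oxy]-8-methyl-1-oxodeca-4,8-dien-2-yl 2-methylprop-2-enoate | C=C(C)C(=O)O[C@@H](C=O)C/C(COC(C)=O)=C/CC/C(C)=C/CO[Si](C)(C)C(C)(C)C | intermediate
14 | methyl propiolate | C#CC(=O)OC | starting material
15 | [1-(methoxycarbonyl)ethenyl]bis(2-methylpropyl)aluminium | C=C(C(=O)OC)[Al](CC(C)C)CC(C)C | intermediate (not isolated)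
16 | methyl (4R,6Z,10E)-6-(acetoxymethyl)-12-[(tert-butyldimethylsilyl)oxy]-3-hydroxy-10-methyl-4-[(2-methylprop-2-enoyl)oxy]-2-methylidenedodeca-6,10-dienoate (C3 epimers) | C=C(C)C(=O)O[C@@H](C(O)C(=C)C(=O)OC)C/C(COC(C)=O)=C/CC/C(C)=C/CO[Si](C)(C)C(C)(C)C | intermediate
17 | methyl (2Z,4R,6Z,10E)-6-(acetoxymethyl)-2-(bromomethyl)-12-[(tert-butyldimethylsilyl)oxy]-10-methyl-4-[(2-methylprop-2-enoyl)oxy]dodeca-2,6,10-trienoate | C=C(C)C(=O)O[C@@H](/C=C(\CBr)C(=O)OC)C/C(COC(C)=O)=C/CC/C(C)=C/CO[Si](C)(C)C(C)(C)C | intermediate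
18 | methyl (2Z,4R,6Z,10E)-6-(acetoxymethyl)-2-(bromomethyl)-10-methyl-4-[(2-methylprop-2-enoyl)oxy]-12-oxododeca-2,6,10-trienoate | C=C(C)C(=O)O[C@@H](/C=C(\CBr)C(=O)OC)C/C(COC(C)=O)=C/CC/C(C)=C/C=O | intermediate
19 | methyl (2Z,4R)-5-{(2S,3R)-2-(acetoxymethyl)-3-[(3E)-3-methyl-5-oxopent-3-en-1-yl]oxiran-2-yl}-2-(bromomethyl)-4-[(2-methylprop-2-enoyl)oxy]pent-2-enoate | C=C(C)C(=O)O[C@@H](/C=C(\CBr)C(=O)OC)C[C@@]1(COC(C)=O)O[C@@H]1CC/C(C)=C/C=O | intermediate
20 | methyl 2-[14-acetoxy-1,10-epoxy-6-hydroxy-8-(methacryloyloxy)germacr-4E-en-7-yl]prop-2-enoate, the seco-lactone of 21 with the same spatial arrangement at C1, C6, C7, C8 and C10 | C=C(C)C(=O)O[C@@H]1C[C@@]2(COC(C)=O)O[C@@H]2CC/C(C)=C/[C@@H](O)[C@@H]1C(=C)C(=O)OC | intermediate (not isolated)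
21 | (1R,6R,7R,8R,10S,4E)-14-acetoxy-1,10-epoxy-8-(methacryloyloxy)germacra-4,11(13)-dien-12,6-olide (CNP0150481.3) | C=C(C)C(=O)O[C@@H]1C[C@@]2(COC(C)=O)O[C@@H]2CC/C(C)=C/[C@H]2OC(=O)C(=C)[C@@H]21 | target

## Step count and risks

Total step count: 12. Longest linear sequence: 11 steps (1 → 21 through steps 1–5 and 7–12; step 6 is a one-step side branch).

**Step 7 (new α-methacryloyloxylation).** It can fail through polymerisation or decomposition of 12, acylation of the amine catalyst, or conjugate addition of the enamine to the acrylate. The fallback uses known chemistry only, sets out from 10 and comes back at 13. L-Proline-catalysed α-aminoxylation of 10 with nitrosobenzene (gives R at C8), quenched in the flask with NaBH4, gives the (R)-anilinooxy alcohol F1. Zn dust in AcOH/THF cleaves the N–O bond to the (R)-1,2-diol F2. TESCl and imidazole at −78 °C silylate only the primary hydroxyl to give the triethylsilyl ether F3. Methacrylic anhydride, Et3N and DMAP esterify the C8 hydroxyl to give the methacrylate F4. Swern conditions (oxalyl chloride, DMSO, Et3N) then oxidise the primary triethylsilyl ether directly to aldehyde 13 while the tert-butyldimethylsilyl ether stays.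

**Step 11 (Shi epoxidation beside an allylic bromide and an enal).** It can fail through loss of bromide to peroxide or carbonate nucleophiles, or through oxidation of the aldehyde. The fallback changes the order of ring formation, sets out from 18 and comes back at 21. CrCl2 under the conditions of step 12 closes 18 to the diene hydroxy ester F5, which lactonises to the germacra-1(10),4-dienolide F6 (14-acetoxy-8β-methacryloyloxy-costunolide). F6 is then epoxidised with catalytic Shi ketone at pH 10.5 (no bromide is left) or with buffered mCPBA. The 4,5-olefin is deactivated by the allylic lactone oxygen and peracids attack 1(10)-E germacrolides from the outer face, so the 1β,10α-epoxide 21 is expected; site selectivity between the two ring olefins is the uncertainty of this variant.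

**Step 12 (chromium macrocyclisation).** It can fail through reductive 1,4-elimination of the C8 carboxylate from the allylchromium, through oligomerisation, or by closing on the wrong face (the 6,7-bis-epimer). The fallback replaces the reducible bromide by an allylsilane, sets out from 13 and comes back at 20. Horner–Wadsworth–Emmons reaction of 13 with methyl 2-(dimethoxyphosphoryl)-3-(trimethylsilyl)propanoate F7 (from trimethyl phosphonoacetate, (iodomethyl)trimethylsilane and NaH) gives the 2-(trimethylsilylmethyl)enoate F8, mainly the isomer with C8 cis to CH2SiMe3. DDQ as in step 10 gives the enal F9. Catalytic Shi epoxidation at pH 10.5 gives the epoxy enal F10. Fluoride (tetrabutylammonium difluorotriphenylsilicate or TBAF, THF, high dilution) then triggers an intramolecular Hosomi–Sakurai-type allylation of the C6 aldehyde; no low-valent metal sits next to the C8 ester, and the product 20 lactonises to 21 as in step 12.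

## Further compounds

F1 | step 7 | (2R,4Z,8E)-4-(acetoxymethyl)-2-(anilinooxy)-10-[(tert-butyldimethylsilyl)oxy]-8-methyldeca-4,8-dien-1-ol | O(Nc1ccccc1)[C@@H](CO)C/C(COC(C)=O)=C/CC/C(C)=C/CO[Si](C)(C)C(C)(C)C
F2 | step 7 | (2R,4Z,8E)-4-(acetoxymethyl)-10-[(tert-butyldimethylsilyl)oxy]-8-methyldeca-4,8-diene-1,2-diol | O[C@@H](CO)C/C(COC(C)=O)=C/CC/C(C)=C/CO[Si](C)(C)C(C)(C)C
F3 | step 7 | primary triethylsilyl ether of F2 | O[C@@H](CO[Si](CC)(CC)CC)C/C(COC(C)=O)=C/CC/C(C)=C/CO[Si](C)(C)C(C)(C)C
F4 | step 7 | C8 methacrylate of F3 | C=C(C)C(=O)O[C@@H](CO[Si](CC)(CC)CC)C/C(COC(C)=O)=C/CC/C(C)=C/CO[Si](C)(C)C(C)(C)C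
F5 | step 11 | methyl 2-[14-acetoxy-6-hydroxy-8-(methacryloyloxy)germacra-1(10)Z,4E-dien-7-yl]prop-2-enoate | C=C(C)C(=O)O[C@@H]1C/C(COC(C)=O)=C/CC/C(C)=C/[C@@H](O)[C@@H]1C(=C)C(=O)OC
F6 | step 11 | 14-acetoxy-8β-(methacryloyloxy)germacra-1(10)Z,4E,11(13)-trien-12,6α-olide | C=C(C)C(=O)O[C@@H]1C/C(COC(C)=O)=C/CC/C(C)=C/[C@H]2OC(=O)C(=C)[C@@H]21
F7 | step 12 | methyl 2-(dimethoxyphosphoryl)-3-(trimethylsilyl)propanoate | COC(=O)C(C[Si](C)(C)C)P(=O)(OC)OC
F8 | step 12 | analogue of 17 with CH2SiMe3 in place of CH2Br | C=C(C)C(=O)O[C@@H](/C=C(\C[Si](C)(C)C)C(=O)OC)C/C(COC(C)=O)=C/CC/C(C)=C/CO[Si](C)(C)C(C)(C)C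
F9 | step 12 | analogue of 18 with CH2SiMe3 in place of CH2Br | C=C(C)C(=O)O[C@@H](/C=C(\C[Si](C)(C)C)C(=O)OC)C/C(COC(C)=O)=C/CC/C(C)=C/C=O
F10 | step 12 | analogue of 19 with CH2SiMe3 in place of CH2Br | C=C(C)C(=O)O[C@@H](/C=C(\C[Si](C)(C)C)C(=O)OC)C[C@@]1(COC(C)=O)O[C@@H]1CC/C(C)=C/C=O
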